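**Retrosynthetic overview**
- The strategy rests on ring carbon C5 of the oxolane: it is an ether carbon on ring O1 and also propargylic. Cutting the enyne at its C(sp)–C(sp2) bond leaves a terminal ethynyl group on C5, which is what a copper allenylidene needs.
- The O1–C5 bond is therefore closed from an open-chain C1–C10 hydroxy propargylic pentafluorobenzoate, used as a mixture of carbinol epimers and funnelled to one ring isomer by a chiral copper–pybox catalyst.
- The chain is built from (S)-1,2-epoxy-5-hexene (its carbinol carbon becomes ring C2), methyl propiolate and ethynylmagnesium bromide.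
- The side chain is a (1E,7Z,9Z)-bromo-iodo-decatriene from a Z-selective Wittig reaction; it is joined last by Sonogashira coupling at the iodide.
- Order: linear chain, then the single oxolane ring, then the side-chain coupling.

Key step: step 7

Remark: the sense of induction of Ph-pybox in this intramolecular etherification cannot be predicted with confidence, so the ligand antipode is fixed by one trial run with each enantiomer; catalyst-bound species of the catalytic cycles are described in the Why lines and carry no number.

**Route**

Step 1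
Reactants: 1 (S)-1,2-epoxy-5-hexene; 2 methyl propiolate
Product: 4 methyl (5S)-5-hydroxynon-8-en-2-ynoate, via methyl 3-lithiopropiolate 3 (not isolated)
Conditions: 2, n-BuLi, THF, −78 °C; BF3·OEt2 then 1, −78 °C; aq NH4Cl
Reagents that add atoms: none
Why: BF3-assisted opening of a terminal epoxide by a lithium acetylide (Yamaguchi–Hirao alkynylation) takes place at the unhindered CH2 terminus, so the carbinol C–O bond and its configuration pass unchanged into 4.

Step 2
Reactants: 4 methyl (5S)-5-hydroxynon-8-en-2-ynoate
Product: 5 methyl (5S)-5-(tert-butyldimethylsilyloxy)non-8-en-2-ynoate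
Conditions: TBSCl, imidazole, DMF, rt
Reagents that add atoms: tert-butyldimethylsilyl chloride, CC(C)(C)[Si](C)(C)Cl
Why: Imidazole-promoted silylation of a secondary alcohol is routine and masks the hydroxyl that would otherwise form a lactol with the aldehyde made next.

Step 3
Reactants: 5 methyl (5S)-5-(tert-butyldimethylsilyloxy)non-8-en-2-ynoate
Product: 7 methyl (5S)-5-(tert-butyldimethylsilyloxy)-8-oxooct-2-ynoate, via secondary ozonide 6 (not isolated)
Conditions: O3, CH2Cl2, −78 °C (Sudan Red 7B end point); Me2S, −78 °C to rt
Reagents that add atoms: ozone, [O-][O+]=O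
Why: Ozonolysis with reductive work-up cleaves the electron-rich terminal alkene far faster than the electron-poor conjugated alkyne, and the indicator dye stops the ozone feed before the ynoate is attacked.

Step 4
Reactants: 7 methyl (5S)-5-(tert-butyldimethylsilyloxy)-8-oxooct-2-ynoate
Product: 8 methyl (5R)-5-(tert-butyldimethylsilyloxy)-8-oxooctanoate
Conditions: H2 (1 atm), Pd/C (10% palladium on carbon), EtOAc, rt
Reagents that add atoms: none
Why: Heterogeneous catalytic hydrogenation saturates the ynoate while the aliphatic aldehyde and the silyl ether are inert in neutral ethyl acetate; the centre is untouched and its descriptor changes only because the ranking of the two chains switches.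

Step 5
Reactants: 8 methyl (5R)-5-(tert-butyldimethylsilyloxy)-8-oxooctanoate; 9 ethynylmagnesium bromide
Product: 11 methyl (5R)-5-(tert-butyldimethylsilyloxy)-8-(pentafluorobenzoyloxy)dec-9-ynoate (both C8 epimers), via bromomagnesium alkoxide 10 (not isolated)
Conditions: 9 (1.1 equiv), THF, −78 °C; C6F5COCl (1.5 equiv), −78 °C to 0 °C
Reagents that add atoms: pentafluorobenzoyl chloride, O=C(Cl)c1c(F)c(F)c(F)c(F)c1F
Why: Grignard 1,2-addition to the aldehyde is much faster than attack on the methyl ester at −78 °C, the magnesium alkoxide is acylated in the flask by the acid chloride, and no control at C8 is wanted because step 7 erases that centre.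

Step 6
Reactants: 11 methyl (5R)-5-(tert-butyldimethylsilyloxy)-8-(pentafluorobenzoyloxy)dec-9-ynoate (both C8 epimers)
Product: 12 methyl (5R)-5-hydroxy-8-(pentafluorobenzoyloxy)dec-9-ynoate (both C8 epimers)
Conditions: HF·pyridine, pyridine, THF, 0 °C; cold aq NaHCO3 work-up, used at once
Reagents that add atoms: none
Why: Fluoride-driven desilylation under pyridine buffering removes the secondary silyl ether without touching the activated aryl ester or the alkyne, and cold buffered handling with immediate use should keep the δ-hydroxy ester from closing to the lactone.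

Step 7
Reactants: 12 methyl (5R)-5-hydroxy-8-(pentafluorobenzoyloxy)dec-9-ynoate (both C8 epimers)
Product: 13 methyl 4-[(2R,5S)-5-ethynyloxolan-2-yl]butanoate
Conditions: (CuOTf)2·C6H6 (5 mol%, monovalent copper), (S,S)- or (R,R)-Ph-pybox [2,6-bis(4-phenyl-4,5-dihydrooxazol-2-yl)pyridine] (10 mol%, the antipode matched to C2), iPr2NEt (1.5 equiv), THF (0.02 M), 0 °C to rt
Reagents that add atoms: none
Why: Proposed new method: monovalent copper and the amine turn the terminal alkyne of 12 into a copper acetylide, loss of pentafluorobenzoate gives a copper allenylidene whose γ-carbon (chain C8) is trigonal, so both C8 epimers merge into one intermediate before the C5 hydroxyl adds to that carbon and the resulting copper acetylide is protonated to release 13 and the catalyst. The closest known reaction type is the copper–pybox-catalysed enantioselective propargylic etherification with alcohols and phenols, together with the intramolecular propargylic amination of terminal propargylic esters, both through copper allenylidenes and with pentafluorobenzoate as leaving group for aliphatic cases; an intramolecular oxygen nucleophile on an aliphatic ester that already carries a stereocentre has not been shown. The oxolane closes in a 5-exo-trig mode, the oxygen on chain C5 becoming ring O1 and chain C8 becoming ring C5. The new centre at ring C5 (S) is set by the chiral pybox pocket, which leaves one face of the allenylidene open, and ring C2 is not touched. The step needs face selectivity for the 2,5-trans ring, which the catalyst must supply because the remote C2 chain gives little bias, and chemoselectivity over β-hydrogen loss to an enyne, intermolecular etherification and δ-lactonisation, which the fast tethered five-ring closure, high dilution, an aprotic solvent and a mild amine base at room temperature are chosen to secure.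

Step 8
Reactants: 14 hept-6-yn-1-ol
Product: 16 (E)-7-iodohept-6-en-1-ol, via alkenylzirconocene alkoxide 15 (not isolated)
Conditions: Cp2Zr(H)Cl (2.2 equiv), THF, 0 °C to rt; I2, 0 °C; aq Na2S2O3
Reagents that add atoms: iodine, II
Why: Hydrozirconation adds Zr–H syn and anti-Markovnikov to the terminal alkyne (one extra equivalent is consumed by the hydroxyl) and iodinolysis of the C–Zr bond proceeds with retention, which should give the E-iodoalkene only.

Step 9
Reactants: 16 (E)-7-iodohept-6-en-1-ol
Product: 17 (E)-1,7-diiodohept-1-ene
Conditions: I2, PPh3, imidazole, CH2Cl2, 0 °C to rt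
Reagents that add atoms: iodine, II
Why: Appel iodination converts the primary alcohol into the iodide under neutral conditions that leave the alkenyl iodide and its geometry alone.

Step 10
Reactants: 17 (E)-1,7-diiodohept-1-ene
Product: 18 [(E)-7-iodohept-6-enyl]triphenylphosphonium iodide
Conditions: PPh3, MeCN, reflux, dark
Reagents that add atoms: triphenylphosphine, c1ccc(cc1)P(c1ccccc1)c1ccccc1
Why: SN2 quaternisation of the phosphine occurs only at the primary alkyl iodide, since an alkenyl iodide does not react with a phosphine without a metal catalyst.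

Step 11
Reactants: 19 ethyl (Z)-3-bromoacrylate
Product: 20 (Z)-3-bromoprop-2-en-1-ol
Conditions: iBu2AlH (2.2 equiv), CH2Cl2, −78 °C; aq potassium sodium tartrate (KNaC4H4O6)
Reagents that add atoms: none
Why: Hydride reduction of the conjugated ester with iBu2AlH at low temperature stops at the allylic alcohol and should leave the C–Br bond and the Z geometry intact.

Step 12
Reactants: 20 (Z)-3-bromoprop-2-en-1-ol
Product: 21 (Z)-3-bromopropenal
Conditions: MnO2 (activated, excess), CH2Cl2, 0 °C, dark; filtered and used cold at once
Reagents that add atoms: none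
Why: Allylic oxidation on MnO2 is neutral and heterogeneous, so the labile Z-bromoenal is obtained without acid or base that would isomerise it.

Step 13
Reactants: 18 [(E)-7-iodohept-6-enyl]triphenylphosphonium iodide; 21 (Z)-3-bromopropenal
Product: 23 (1E,7Z,9Z)-10-bromo-1-iododeca-1,7,9-triene, via phosphonium ylide 22 (not isolated)
Conditions: NaN(SiMe3)2 (1.0 equiv), THF, −78 °C; then 21, −78 °C to 0 °C, dark
Reagents that add atoms: none
Why: A Wittig reaction of a non-stabilised ylide under lithium-free conditions closes the cis oxaphosphetane under kinetic control and should give the 7Z alkene, while the E-iodoalkene and the Z-bromoalkene are carried over unchanged.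

Step 14
Reactants: 13 methyl 4-[(2R,5S)-5-ethynyloxolan-2-yl]butanoate; 23 (1E,7Z,9Z)-10-bromo-1-iododeca-1,7,9-triene
Product: 24 methyl 4-[(2R,5S)-5-[(3E,9Z,11Z)-12-bromododeca-3,9,11-trien-1-ynyl]oxolan-2-yl]butanoate (target)
Conditions: Pd(PPh3)4 (5 mol%, zerovalent palladium), CuI (10 mol%, copper monoiodide), piperidine, THF, 0 °C to rt, degassed, dark
Reagents that add atoms: none
Why: In a Sonogashira coupling, oxidative addition of zerovalent palladium into the alkenyl C–I bond is much faster than into the alkenyl C–Br bond at or below room temperature and proceeds with retention, so the E-enyne should form with the Z-bromodiene left in place.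

**Compound list**

1 | (S)-1,2-epoxy-5-hexene | C=CCC[C@H]1CO1 | starting material
2 | methyl propiolate | COC(=O)C#C | starting material
3 | methyl 3-lithiopropiolate | COC(=O)C#C[Li] | intermediate
4 | methyl (5S)-5-hydroxynon-8-en-2-ynoate | COC(=O)C#CC[C@@H](O)CCC=C | intermediate
5 | methyl (5S)-5-(tert-butyldimethylsilyloxy)non-8-en-2-ynoate | COC(=O)C#CC[C@@H](O[Si](C)(C)C(C)(C)C)CCC=C | intermediate
6 | secondary ozonide, methyl (5S)-5-(tert-butyldimethylsilyloxy)-7-(1,2,4-trioxolan-3-yl)hept-2-ynoate | COC(=O)C#CC[C@@H](O[Si](C)(C)C(C)(C)C)CCC1OCOO1 | intermediate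
7 | methyl (5S)-5-(tert-butyldimethylsilyloxy)-8-oxooct-2-ynoate | COC(=O)C#CC[C@@H](O[Si](C)(C)C(C)(C)C)CCC=O | intermediate
8 | methyl (5R)-5-(tert-butyldimethylsilyloxy)-8-oxooctanoate | COC(=O)CCC[C@@H](O[Si](C)(C)C(C)(C)C)CCC=O | intermediate
9 | ethynylmagnesium bromide | C#C[Mg]Br | starting material
10 | bromomagnesium alkoxide of methyl (5R)-5-(tert-butyldimethylsilyloxy)-8-hydroxydec-9-ynoate (both C8 epimers) | COC(=O)CCC[C@@H](O[Si](C)(C)C(C)(C)C)CCC(O[Mg]Br)C#C | intermediate
11 | methyl (5R)-5-(tert-butyldimethylsilyloxy)-8-(pentafluorobenzoyloxy)dec-9-ynoate (both C8 epimers) | COC(=O)CCC[C@@H](O[Si](C)(C)C(C)(C)C)CCC(OC(=O)c1c(F)c(F)c(F)c(F)c1F)C#C | intermediate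
12 | methyl (5R)-5-hydroxy-8-(pentafluorobenzoyloxy)dec-9-ynoate (both C8 epimers) | COC(=O)CCC[C@@H](O)CCC(OC(=O)c1c(F)c(F)c(F)c(F)c1F)C#C | intermediate
13 | methyl 4-[(2R,5S)-5-ethynyloxolan-2-yl]butanoate | COC(=O)CCC[C@@H]1CC[C@@H](C#C)O1 | intermediate
14 | hept-6-yn-1-ol | C#CCCCCCO | starting material
15 | alkenylzirconocene alkoxide, (E)-Cp2Zr(Cl)CH=CH(CH2)5OZr(Cl)Cp2 (Cp drawn σ-bound) | Cl[Zr](/C=C/CCCCCO[Zr](Cl)(C1C=CC=C1)C1C=CC=C1)(C1C=CC=C1)C1C=CC=C1 | intermediate
16 | (E)-7-iodohept-6-en-1-ol | OCCCCC/C=C/I | intermediate
17 | (E)-1,7-diiodohept-1-ene | ICCCCC/C=C/I | intermediate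
18 | [(E)-7-iodohept-6-enyl]triphenylphosphonium iodide | I/C=C/CCCCC[P+](c1ccccc1)(c1ccccc1)c1ccccc1.[I-] | intermediate
19 | ethyl (Z)-3-bromoacrylate | CCOC(=O)/C=C\Br | starting material
20 | (Z)-3-bromoprop-2-en-1-ol | OC/C=C\Br | intermediate
21 | (Z)-3-bromopropenal | O=C/C=C\Br | intermediate
22 | phosphonium ylide, [(E)-7-iodohept-6-enylidene]triphenylphosphorane | I/C=C/CCCCC=P(c1ccccc1)(c1ccccc1)c1ccccc1 | intermediate
23 | (1E,7Z,9Z)-10-bromo-1-iododeca-1,7,9-triene | I/C=C/CCCC/C=C\C=C/Br | intermediate
24 | methyl 4-[(2R,5S)-5-[(3E,9Z,11Z)-12-bromododeca-3,9,11-trien-1-ynyl]oxolan-2-yl]butanoate | COC(=O)CCC[C@@H]1CC[C@@H](C#C/C=C/CCCC/C=C\C=C/Br)O1 | target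

**Step count and risks**

Total step count: 14. Longest linear sequence: 8 steps (steps 1 to 7 and step 14, from epoxide 1).

Steps most likely to fail:

1. Step 7 (proposed new method). The ring closure may suffer from poor face selectivity at the allenylidene, from β-hydrogen loss to a conjugated enyne, from slow ionisation of the aliphatic ester in an aprotic medium, or from lactonisation of the hydroxy ester. The fallback uses known chemistry and sets out from aldehyde 8. Methylenation with Ph3P=CH2 (from methyltriphenylphosphonium bromide and NaN(SiMe3)2, THF, −78 to 0 °C) should give methyl (5R)-5-(tert-butyldimethylsilyloxy)non-8-enoate F1. Desilylation with HF·pyridine should give methyl (5R)-5-hydroxynon-8-enoate F2. A Mukaiyama aerobic oxidative cyclisation (Co(modp)2, divalent cobalt, modp = 1-morpholinocarbamoyl-4,4-dimethylpentane-1,3-dionate, O2, tBuOOH, iPrOH, 55 °C), a reaction type known to favour 2,5-trans oxolanes strongly, should close the ring to methyl 4-[(2R,5S)-5-(hydroxymethyl)oxolan-2-yl]butanoate F3. Dess–Martin oxidation should give methyl 4-[(2R,5S)-5-formyloxolan-2-yl]butanoate F4, and Ohira–Bestmann homologation (dimethyl (1-diazo-2-oxopropyl)phosphonate, K2CO3, MeOH, 0 °C) comes back to the route at ethynyl oxolane 13.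

2. Step 13. The Z-bromoenal may isomerise to the E isomer before or during olefination, base may strip HBr from it, or Z selectivity may erode with the conjugated aldehyde. The fallback builds the bromodiene one alkene at a time and sets out from iodoalkenol 16. Dess–Martin oxidation should give (E)-7-iodohept-6-enal F5. Still–Gennari olefination (methyl bis(2,2,2-trifluoroethyl)phosphonoacetate, KN(SiMe3)2, 18-crown-6, THF, −78 °C) should give methyl (2Z,8E)-9-iodonona-2,8-dienoate F6. Reduction with iBu2AlH should give (2Z,8E)-9-iodonona-2,8-dien-1-ol F7, and MnO2 oxidation should give (2Z,8E)-9-iodonona-2,8-dienal F8. Z-selective bromomethylenation with Ph3P=CHBr (from (bromomethyl)triphenylphosphonium bromide and NaN(SiMe3)2, THF, −78 °C) comes back to the route at triene 23.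

3. Step 14. Palladium may also insert at the bromodiene terminus, the alkyne may homocouple oxidatively, or the Z,Z-bromodiene may drift in geometry under palladium and amine. The fallback couples before any alkenyl bromide is present and sets out from ethynyl oxolane 13 and iodoalkenol 16. Their Sonogashira coupling (same catalyst system) should give methyl 4-[(2R,5S)-5-[(E)-9-hydroxynon-3-en-1-ynyl]oxolan-2-yl]butanoate F9. Appel iodination should give methyl 4-[(2R,5S)-5-[(E)-9-iodonon-3-en-1-ynyl]oxolan-2-yl]butanoate F10. Heating with PPh3 in MeCN should give [(E)-9-[(2S,5R)-5-(4-methoxy-4-oxobutyl)oxolan-2-yl]non-6-en-8-ynyl]triphenylphosphonium iodide F11. Its ylide (NaN(SiMe3)2, THF, −78 °C) with (Z)-3-bromopropenal 21 comes back to the route at target 24.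

**Further compounds**

F1 | step 7 | methyl (5R)-5-(tert-butyldimethylsilyloxy)non-8-enoate | COC(=O)CCC[C@@H](O[Si](C)(C)C(C)(C)C)CCC=C
F2 | step 7 | methyl (5R)-5-hydroxynon-8-enoate | COC(=O)CCC[C@@H](O)CCC=C
F3 | step 7 | methyl 4-[(2R,5S)-5-(hydroxymethyl)oxolan-2-yl]butanoate | COC(=O)CCC[C@@H]1CC[C@@H](CO)O1
F4 | step 7 | methyl 4-[(2R,5S)-5-formyloxolan-2-yl]butanoate | COC(=O)CCC[C@@H]1CC[C@@H](C=O)O1
F5 | step 13 | (E)-7-iodohept-6-enal | O=CCCCC/C=C/I
F6 | step 13 | methyl (2Z,8E)-9-iodonona-2,8-dienoate | COC(=O)/C=C\CCCC/C=C/I
F7 | step 13 | (2Z,8E)-9-iodonona-2,8-dien-1-ol | OC/C=C\CCCC/C=C/I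
F8 | step 13 | (2Z,8E)-9-iodonona-2,8-dienal | O=C/C=C\CCCC/C=C/I
F9 | step 14 | methyl 4-[(2R,5S)-5-[(E)-9-hydroxynon-3-en-1-ynyl]oxolan-2-yl]butanoate | COC(=O)CCC[C@@H]1CC[C@@H](C#C/C=C/CCCCCO)O1
F10 | step 14 | methyl 4-[(2R,5S)-5-[(E)-9-iodonon-3-en-1-ynyl]oxolan-2-yl]butanoate | COC(=O)CCC[C@@H]1CC[C@@H](C#C/C=C/CCCCCI)O1
F11 | step 14 | [(E)-9-[(2S,5R)-5-(4-methoxy-4-oxobutyl)oxolan-2-yl]non-6-en-8-ynyl]triphenylphosphonium iodide | COC(=O)CCC[C@@H]1CC[C@@H](C#C/C=C/CCCCC[P+](c2ccccc2)(c2ccccc2)c2ccccc2)O1.[I-]
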